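(Readings and results come from a simulation for an exercise, noise included.)

In a one-step world substrate and reagent turn into product while the catalyst stands by, and the flask stops when its limiting reagent is used up; the autumn run levels off far short of that.

all flasks: substrate 200 mM
- autumn: reagent 300 mM; free catalyst 2.00 mM
- spring: reagent 150 mM; free catalyst 2.00 mM
- midnight: reagent 300 mM; free catalyst 6.00 mM; time 44 min

| run | time / min | [product] / mM |
|---|---|---|
| autumn run | 3.4 | 10.9 |
| autumn run | 10 | 24.2 |
| autumn run | 19 | 34.6 |
| autumn run | 31 | 42.2 |
| autumn run | 44 | 43.9 |
| spring run | 3.4 | 9.4 |
| spring run | 10 | 24.2 |
| spring run | 19 | 35.7 |
| spring run | 31 | 41.0 |
| spring run | 44 | 42.8 |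

(standard deviation of a reading: 0.6 mM)

- Overall: substrate + reagent -> product, with free catalyst as catalyst.
- Constant volume, constant temperature.
- Readings of a species count what is bound in complexes too.
- An order is taken over about fifteen percent of the charge, up and down.

* order of the initial rate in [reagent], near the charge of the autumn run, the rate being that where two percent of its substrate are product
* product in the midnight run at 44 min, as a share of the substrate charged

I sort the autumn run by clocks, fastest first. The reagent's step shows no clock of its own: at 10 min the spring run, with half the reagent, holds 24.2 mM of product, and the autumn run holds 24.2 mM, so from this pair of readings, with their scatter, I put the order in reagent near zero, at 0. Next comes the fading of the rate. The first autumn reading gives an average rate of 3.21 mM/min, and at that pace the 43.9 mM of the last reading takes 13.7 min. Slowest is the substrate, whose autumn charge lasts 62.4 min at that pace, a longer clock. So the autumn run levels off, its last two readings being 42.2 mM and 43.9 mM, with 156 mM of substrate at the last reading, bound forms counted. The spring run levels off nearby with 107 mM of reagent against 256 mM in the autumn run, and I read that as a dying catalyst, not an equilibrium.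

So I count what is left, not what is made. I suppose that each minute takes a share of the substrate present, in proportion to the catalyst, and that the catalyst fades on the same course in the autumn and midnight runs; shares taken in turn multiply, so their logarithms add. At 44 min the autumn run leaves 78.1% of its substrate by that reading and has a value of 0.124 /mM for what I call the dose, the natural logarithm of one over the fraction of substrate left, per unit of free catalyst charged. The midnight run, with 6.00 mM, should then leave the autumn fraction cubed, 47.5%, and so make 52.5%.

The forecast gives an order of 0.05 and a share of 60%, holding that “tripling the catalyst should triple the rate and the plateau”, and its share stands above mine.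

The simulation gives an order of 0.011 and a share of 52.9%.

    free catalyst + substrate → catalyst-substrate complex (34.44 /M/min)
    catalyst-substrate complex + reagent → product + free catalyst (556.8 /M/min)
    free catalyst + substrate ⇌ idle catalyst-substrate complex, settled at all times (14.40 /M)
    free catalyst → spent catalyst (0.2676 /min)

The midnight run as it stands has a dose of 0.125 /mM. It stops short of its substrate because free catalyst passes into spent catalyst, and the same midnight run without that passing shows it, reaching 99.7% at 44 min. Without that passing the midnight run leaves about 0.300% of its substrate, a dose of about 0.968 /mM, larger than the 0.125 /mM it has as it stands.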